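Its constants were chosen freely; the result is computed.

Target is made when partner meets substrate, but the rate constant of partner with the other conformer is 325 times the one with substrate, and substrate keeps turning into that conformer. Partner is the limiting reagent, and every partner that reacts leaves one molecule of product.

all flasks: substrate 10 mM; other conformer 0.100 equiv
- beta: partner 0.700 equiv; a single well-mixed tank run continuously and read at steady state, 3.00 h in it on average
- delta: partner 0.700 equiv; a closed flask charged with all of it at once and left for 1.0 h; time 1.0 h
- theta: partner 0.700 equiv (fed, over 1.00 h); a stirred flask in which partner is dosed at a steady rate over 1.00 h without added volume, worked up at 1.0 h; time 1.0 h
- zeta: partner 0.700 equiv; a single well-mixed tank run continuously and read at steady state, 1.0 h in it on average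

    substrate + partner → target (k1 = 0.12 L mol⁻¹ s⁻¹)
    partner + other conformer → isomer of the product A (k2 = 39 L mol⁻¹ s⁻¹)
    substrate ⇌ other conformer (K3 = 0.092, k3 = 2.1 × 10⁻⁴ s⁻¹)
    target ⇌ isomer of the product B (K4 = 0.88, k4 = 3.4 × 10⁻⁴ s⁻¹)

- the set-up with the highest share of target in all that became target or isomer of the product A or isomer of the product B, at the outlet or at the end ("none" if the first two lie within 2 percentage points) (beta / delta / theta / zeta / none)
- share of target in all that became target or isomer of the product A or isomer of the product B, at the outlet or at the end, beta
- share of target in all that became target or isomer of the product A or isomer of the product B, at the outlet or at the end, delta
- share of target in all that became target or isomer of the product A or isomer of the product B, at the outlet or at the end, theta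
- share of target in all that became target or isomer of the product A or isomer of the product B, at the outlet or at the end, zeta

- the stated concentrations are those of everything mixed, before any reaction; amounts are the same in each set-up
- the feed brings no volume worth counting
- run time (delta): 1.0 h

I divide two rates so that time and substrate both drop out. Per substrate, target forms at the step's constant times partner, and other conformer forms at its own forward constant. The two are equal at a partner level I call the crossover, the forward conformer constant divided by the target constant: 1.75 mM. Their ratio, partner over crossover, works as a selectivity factor that moves with partner. It needs new conformer to meet partner rather than fall back, which holds above 0.0585 mM of partner.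

Now the ladder for delta, fastest first. With the other concentrations held at their charge, partner has a half-life of 0.30 min against the other conformer, shorter than the 0.23 h of substrate toward target. So about 1.00 mM of isomer of the product A forms first, leaving about 6.00 mM partner in delta. Next, with partner taken at its charge, substrate's 0.23 h toward target is shorter than its 0.92 h toward other conformer, forward step alone, by a factor of 4.00.

Each slice of partner then gives target or isomer of the product B in the share partner/(partner + crossover). Summed down to zero partner, that is partner minus crossover times ln(one plus partner over crossover), or 3.40 mM for delta. Then target has a half-life of 0.57 h toward isomer of the product B, forward step alone, and at equilibrium 53.2 % of the pair is target. Taking all the partner as spent and the pair as fully relaxed, I reckon a share of target of 25.8 % in delta.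

In theta the dose of 7.00 mM h⁻¹ starts below the forward conformer supply of 7.56 mM h⁻¹, so I expect partner to stay low there at the start. My reckoning stops short of the tanks, but I pick delta.

The forecast also picks delta, with 4.6 % for beta, 28.7 % for delta at the hour, 14.7 % for theta and 19.5 % for zeta. Its words on theta are: “low partner favours the conformer path”. My delta figure is for full relaxation, its figure for the hour.

The simulation gives delta, with 4.63 % for beta, 29.0 % for delta, 12.8 % for theta and 19.5 % for zeta.

In delta, the estimated 6.00 mM of partner left after the charged conformer stands at 3.43 times the crossover of 1.75 mM, so at that point substrate goes to target 3.43 times as fast as it turns into other conformer by the forward step, and delta reads 29.0 % at the hour. Left ten times as long, delta reads 26.4 % at 10.0 h and theta reads 9.47 % at 10.0 h.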